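The target is cut at the C6–C8'' biaryl bond. Ring A of the acacetin unit carries O5 between the quaternary C4a and C6–H, and the phloroacetophenone ring carries, next to its brominated carbon (future C8''), the phenol that later becomes O1''. Joining these two oxygens through a diisopropylsilylene bridge lets a palladium-catalysed C–H arylation forge the tetra-ortho-oxygenated axis in one operation, closing a temporary seven-membered dioxasilepine and fixing the 6,8''-connectivity. The precursor is the mixed bis(aryloxy)silane of 7-O-benzylacacetin and a 3-bromo-2-hydroxyacetophenone whose ether next to bromine is MOM, not benzyl, so that no benzo[c]chromene can form.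

Key step: step 7

Assumption: the target SMILES defines no sense of the C6–C8'' axis, so the biaryl is made as the racemate and no atropselective element is built in.
Abbreviations and locants: MOM = methoxymethyl, Bn = benzyl; unprimed locants belong to the acacetin unit, double-primed to the apigenin unit, and 4''' is the para position of its 2-aryl ring.

Step 1
Reactants: 1 2',4',6'-trihydroxyacetophenone; 2 4-methoxybenzoyl chloride
Product: 4 acacetin, via 1,3-diketone 3 (not isolated)
Conditions: LiHMDS (5 equiv), THF, −78 °C, then 2, −78 °C → rt; aq. HCl quench; crude in AcOH, H2SO4 (cat.), 95 °C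
Reagents that add atoms: none
Why: The lithium polyanion of 1 is acylated on carbon at its ketone enolate by the aroyl chloride (crossed Claisen acylation, the direct variant of the Baker–Venkataraman route) and the resulting 2-hydroxyaryl 1,3-diketone cyclodehydrates under acid to the flavone, a sequence established for 5,7-dihydroxyflavones from this very ketone.

Step 2
Reactants: 4 acacetin
Product: 5 7-O-benzylacacetin
Conditions: BnBr (1.05 equiv), K2CO3 (1.1 equiv), DMF, rt
Reagents that add atoms: benzyl bromide, BrCc1ccccc1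
Why: Williamson etherification should take the acidic, unchelated 7-OH only, because the 5-OH is held in a hydrogen bond to the C4 carbonyl and is far less nucleophilic.

Step 3
Reactants: 1 2',4',6'-trihydroxyacetophenone
Product: 6 1-[2,6-dihydroxy-4-(methoxymethoxy)phenyl]ethanone
Conditions: MOMCl (1.0 equiv), K2CO3 (1.1 equiv), acetone, 0 °C → rt
Reagents that add atoms: chloromethyl methyl ether, COCCl
Why: Williamson-type acetal formation with one equivalent of electrophile should go to the para hydroxyl, the most acidic and the only one not chelated to the acetyl group.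

Step 4
Reactants: 6 1-[2,6-dihydroxy-4-(methoxymethoxy)phenyl]ethanone
Product: 7 1-[2-(benzyloxy)-6-hydroxy-4-(methoxymethoxy)phenyl]ethanone
Conditions: BnBr (1.05 equiv), K2CO3 (1.2 equiv), acetone, reflux
Reagents that add atoms: benzyl bromide, BrCc1ccccc1
Why: Williamson etherification of one of the two equivalent chelated hydroxyls should stop at the mono-ether, since the remaining hydroxyl is then bound more firmly to the carbonyl and is more hindered.

Step 5
Reactants: 7 1-[2-(benzyloxy)-6-hydroxy-4-(methoxymethoxy)phenyl]ethanone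
Product: 8 1-[6-(benzyloxy)-3-bromo-2-hydroxy-4-(methoxymethoxy)phenyl]ethanone
Conditions: NBS (1.0 equiv), CH2Cl2, −20 → 0 °C
Reagents that add atoms: N-bromosuccinimide, O=C1CCC(=O)N1Br
Why: Electrophilic aromatic bromination of 2-hydroxy-4,6-dialkoxyacetophenones goes ortho to the free chelated phenol, neutral NBS spares the MOM acetal, and the position is to be confirmed by NOE from the remaining aromatic proton to both OCH2 groups before going on.

Step 6
Reactants: 8 1-[6-(benzyloxy)-3-bromo-2-hydroxy-4-(methoxymethoxy)phenyl]ethanone; 9 dichlorodiisopropylsilane; 5 7-O-benzylacacetin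
Product: 11 mixed diisopropylsilylene diether (O2 of 8 and O5 of 5), via chlorosilane 10 (not isolated)
Conditions: 8, NaH (1.0 equiv), THF, 0 °C, added to iPr2SiCl2 (3 equiv), rt; excess silane removed in vacuo; then sodium phenoxide of 5 (NaH, 1.0 equiv, THF–DMF), 0 °C → rt; non-aqueous work-up, Et3N-deactivated silica
Reagents that add atoms: none
Why: Two successive nucleophilic substitutions at silicon (O-silylation) are ordered so that excess dichlorosilane stops the doubly ortho-substituted phenoxide of 8 at the monochloride and the less hindered 5-phenoxide, freed from its hydrogen bond by deprotonation, then displaces the second chloride.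

Step 7
Reactants: 11 mixed diisopropylsilylene diether
Product: 12 silylene-bridged 6-arylflavone (dibenzo[d,f][1,3,2]dioxasilepine)
Conditions: Pd(OAc)2 (10 mol%), PCy3·HBF4 (20 mol%), Cs2CO3 (2 equiv), caesium pivalate CsO2CCMe3 (30 mol%), 4 Å MS, mesitylene, 130 °C
Reagents that add atoms: none
Why: Zerovalent palladium, formed in situ from Pd(OAc)2 and PCy3, inserts into the C–Br bond at the future C8'', and the arylpalladium pivalate, held over ring A by the O–Si–O bridge, cleaves C6–H by concerted metalation–deprotonation through an eight-membered palladacycle before reductive elimination releases the C6–C8'' bond. The closest known reaction is the palladium-catalysed intramolecular C–H arylation of bis(aryloxy)dialkylsilanes to silylene-bridged 2,2'-biphenols, an extension of carbonate/pivalate-assisted direct arylation. The one new ring, the seven-membered dioxasilepine (C5, O, Si, O, C8a'', C8'', C6), is closed by this aryl–aryl bond formation with both carbons inside the ring. No stereocentre is created, and the bridged axis is formed without control of its sense. The step needs site selectivity on both rings: bromine fixes the carbon of the acetophenone ring, and the tether on O5 can deliver palladium only to C6 because the other ortho position, C4a, is quaternary and C3 and C8 are out of reach. Chemoselectivity is secured by design, since the ether ortho to bromine is a MOM acetal without an arene C–H, so the otherwise facile six-membered benzo[c]chromene closure onto a benzyl ether cannot compete, and the dry non-polar medium keeps the Si–O bonds intact.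

Step 8
Reactants: 12 silylene-bridged 6-arylflavone; 13 4-(benzyloxy)benzaldehyde
Product: 15 (E)-chalcone, via biaryl diol 14 (not isolated)
Conditions: KOH (50% aq., excess), EtOH–THF, rt; 13 (1.5 equiv)
Reagents that add atoms: none
Why: Hydroxide cleaves both aryl–O–Si bonds at once and the liberated 2-hydroxyacetophenone then undergoes Claisen–Schmidt condensation with the non-enolisable aldehyde, dehydration giving the (E)-enone under thermodynamic control.

Step 9
Reactants: 15 (E)-chalcone
Product: 16 tri-O-benzyl-7''-O-MOM biflavone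
Conditions: I2 (10 mol%), DMSO, 120 °C; aq. Na2S2O3 work-up
Reagents that add atoms: none
Why: Iodine-catalysed oxidative cyclisation of a 2'-hydroxychalcone (oxa-Michael closure, then iodination and loss of HI, which DMSO reoxidises) can close only through the phenol freed from silicon, now O1'', because the other ortho oxygen is a benzyl ether that withstands these conditions, and any loss of the MOM group para to the carbonyl would be harmless since the material converges in step 10.

Step 10
Reactants: 16 tri-O-benzyl-7''-O-MOM biflavone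
Product: 18 target biflavone, via 7''-O-MOM biflavone 17 (not isolated)
Conditions: H2 (1 atm), Pd/C (10 wt%), THF–MeOH, rt; filter; then HCl (3 M aq.), MeOH, 50 °C
Reagents that add atoms: none
Why: Hydrogenolysis of the three benzyl aryl ethers followed by acid-catalysed methanolysis of the MOM acetal leaves the 4'-methyl ether untouched, and the mild acid stays well below the conditions of a Wessely–Moser rearrangement.

Compound list
1 | 2',4',6'-trihydroxyacetophenone (phloroacetophenone) | CC(=O)c1c(O)cc(O)cc1O | starting material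
2 | 4-methoxybenzoyl chloride | COc1ccc(cc1)C(Cl)=O | starting material
3 | 1-(4-methoxyphenyl)-3-(2,4,6-trihydroxyphenyl)propane-1,3-dione (formed in situ) | COc1ccc(cc1)C(=O)CC(=O)c1c(O)cc(O)cc1O | intermediate
4 | acacetin, 5,7-dihydroxy-2-(4-methoxyphenyl)-4H-chromen-4-one | COc1ccc(cc1)-c1cc(=O)c2c(O)cc(O)cc2o1 | intermediate
5 | 7-O-benzylacacetin, 7-(benzyloxy)-5-hydroxy-2-(4-methoxyphenyl)-4H-chromen-4-one | COc1ccc(cc1)-c1cc(=O)c2c(O)cc(OCc3ccccc3)cc2o1 | intermediate
6 | 1-[2,6-dihydroxy-4-(methoxymethoxy)phenyl]ethanone | CC(=O)c1c(O)cc(OCOC)cc1O | intermediate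
7 | 1-[2-(benzyloxy)-6-hydroxy-4-(methoxymethoxy)phenyl]ethanone | CC(=O)c1c(O)cc(OCOC)cc1OCc1ccccc1 | intermediate
8 | 1-[6-(benzyloxy)-3-bromo-2-hydroxy-4-(methoxymethoxy)phenyl]ethanone | CC(=O)c1c(O)c(Br)c(OCOC)cc1OCc1ccccc1 | intermediate
9 | dichlorodiisopropylsilane | CC(C)[Si](Cl)(Cl)C(C)C | starting material
10 | 1-[6-(benzyloxy)-3-bromo-2-{[chloro(diisopropyl)silyl]oxy}-4-(methoxymethoxy)phenyl]ethanone (formed in situ) | CC(=O)c1c(O[Si](Cl)(C(C)C)C(C)C)c(Br)c(OCOC)cc1OCc1ccccc1 | intermediate
11 | diisopropylsilylene diether joining O5 of 7-O-benzylacacetin and O2 of bromoacetophenone 8 (key-step precursor) | COc1ccc(cc1)-c1cc(=O)c2c(O[Si](C(C)C)(C(C)C)Oc3c(Br)c(OCOC)cc(OCc4ccccc4)c3C(C)=O)cc(OCc3ccccc3)cc2o1 | intermediate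
12 | silylene-bridged 6-[3-acetyl-4-(benzyloxy)-6-(methoxymethoxy)-2-oxyphenyl]-7-(benzyloxy)-4'-methoxyflavone, O5 and the aryl O2 joined by Si(iPr)2 in a dibenzo[d,f][1,3,2]dioxasilepine (racemic axis) | COc1ccc(cc1)-c1cc(=O)c2c3O[Si](C(C)C)(C(C)C)Oc4c(C(C)=O)c(OCc5ccccc5)cc(OCOC)c4-c3c(OCc3ccccc3)cc2o1 | intermediate
13 | 4-(benzyloxy)benzaldehyde | O=Cc1ccc(OCc2ccccc2)cc1 | starting material
14 | 6-[3-acetyl-4-(benzyloxy)-2-hydroxy-6-(methoxymethoxy)phenyl]-7-(benzyloxy)-5-hydroxy-2-(4-methoxyphenyl)-4H-chromen-4-one (formed in situ) | COc1ccc(cc1)-c1cc(=O)c2c(O)c(-c3c(O)c(C(C)=O)c(OCc4ccccc4)cc3OCOC)c(OCc3ccccc3)cc2o1 | intermediate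
15 | 7-(benzyloxy)-6-{4-(benzyloxy)-3-[(E)-3-(4-(benzyloxy)phenyl)prop-2-enoyl]-2-hydroxy-6-(methoxymethoxy)phenyl}-5-hydroxy-2-(4-methoxyphenyl)-4H-chromen-4-one | COc1ccc(cc1)-c1cc(=O)c2c(O)c(-c3c(O)c(C(=O)/C=C/c4ccc(OCc5ccccc5)cc4)c(OCc4ccccc4)cc3OCOC)c(OCc3ccccc3)cc2o1 | intermediate
16 | 7-(benzyloxy)-6-[5-(benzyloxy)-2-(4-(benzyloxy)phenyl)-7-(methoxymethoxy)-4-oxo-4H-chromen-8-yl]-5-hydroxy-2-(4-methoxyphenyl)-4H-chromen-4-one (racemic axis) | COc1ccc(-c2cc(=O)c3c(O)c(-c4c(OCOC)cc(OCc5ccccc5)c5c(=O)cc(-c6ccc(OCc7ccccc7)cc6)oc45)c(OCc4ccccc4)cc3o2)cc1 | intermediate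
17 | 5,7-dihydroxy-6-[5-hydroxy-2-(4-hydroxyphenyl)-7-(methoxymethoxy)-4-oxo-4H-chromen-8-yl]-2-(4-methoxyphenyl)-4H-chromen-4-one (formed in situ) | COc1ccc(-c2cc(=O)c3c(O)c(-c4c(OCOC)cc(O)c5c(=O)cc(-c6ccc(O)cc6)oc45)c(O)cc3o2)cc1 | intermediate
18 | 5,7-dihydroxy-6-[5,7-dihydroxy-2-(4-hydroxyphenyl)-4-oxo-4H-chromen-8-yl]-2-(4-methoxyphenyl)-4H-chromen-4-one (6,8''-linked acacetin–apigenin dimer, axis unspecified) | COc1ccc(-c2cc(=O)c3c(O)c(-c4c(O)cc(O)c5c(=O)cc(-c6ccc(O)cc6)oc45)c(O)cc3o2)cc1 | target

Total step count: 10 steps.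
Longest linear sequence: 8 steps (steps 3, 4, 5, 6, 7, 8, 9, 10 from compound 1); the acacetin branch (steps 1 and 2) joins at step 6.

Steps most likely to fail

Step 7. Reduction of the C–Br bond or redistribution of the Si–O tether may outrun the slow metalation of the crowded C6–H, and reductive elimination to a tetra-ortho-substituted biaryl may stall. The fallback gives up the tether and joins the rings by Suzuki–Miyaura coupling; it sets out from 5 and 8 and comes back at 14. Compound 5 is iodinated ortho to its chelated 5-OH with benzyltrimethylammonium dichloroiodate and CaCO3 in CH2Cl2–MeOH to give 7-(benzyloxy)-5-hydroxy-6-iodo-2-(4-methoxyphenyl)-4H-chromen-4-one F1. Compound 8 is converted by Miyaura borylation (bis(pinacolato)diboron, KOAc, Pd2(dba)3, XPhos, dioxane, 100 °C) into 1-[6-(benzyloxy)-2-hydroxy-4-(methoxymethoxy)-3-(4,4,5,5-tetramethyl-1,3,2-dioxaborolan-2-yl)phenyl]ethanone F2. Coupling of F1 with F2 (Pd2(dba)3, SPhos, K3PO4, toluene–water, 100 °C) should give the diol 14, which then enters the condensation of step 8. Here the bromine on 8 and the iodine ortho to the 5-OH carry the regiochemistry that the tether carried before.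

Step 6. Exchange of aryloxy groups at silicon may give the two symmetrical bis(aryloxy)silanes, silylation of the hydrogen-bonded 5-OH may stay incomplete, and the product may hydrolyse during isolation. The fallback builds the unsymmetrical silane through a hydridosilane; it sets out from 8 and comes back at 11. Compound 8 is silylated with chlorodiisopropylsilane and imidazole in CH2Cl2 to the robust, purifiable 1-[6-(benzyloxy)-3-bromo-2-[(diisopropylsilyl)oxy]-4-(methoxymethoxy)phenyl]ethanone F3. Its Si–H bond is brominated with NBS in CH2Cl2 at 0 °C to 1-[6-(benzyloxy)-3-bromo-2-{[bromo(diisopropyl)silyl]oxy}-4-(methoxymethoxy)phenyl]ethanone F4, which is used in solution. Addition of the sodium phenoxide of 5 should then give 11 with only one aryloxide ever exposed to a silicon electrophile.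

Step 8. Hydroxide may add to C2 of the existing pyranone during the slow condensation of the hindered ketone, opening the ring and allowing reclosure through O5 with migration of the aryl group from C6 to C8. The fallback avoids hydroxide and the chalcone altogether; it sets out from 12 and comes back at 18. Compound 12 is desilylated with Bu4NF buffered with AcOH in THF at 0 °C to the diol 14, now isolated. Its lithium trianion (LiHMDS, THF, −78 °C) is acylated on carbon with 4-(benzyloxy)benzoyl chloride to 1-[4-(benzyloxy)phenyl]-3-{6-(benzyloxy)-3-[7-(benzyloxy)-5-hydroxy-2-(4-methoxyphenyl)-4-oxo-4H-chromen-6-yl]-2-hydroxy-4-(methoxymethoxy)phenyl}propane-1,3-dione F5. HCl (cat.) in MeOH–THF at 60 °C cyclodehydrates F5 through its only free ortho phenol and removes the MOM group, giving 7-(benzyloxy)-6-[5-(benzyloxy)-2-(4-(benzyloxy)phenyl)-7-hydroxy-4-oxo-4H-chromen-8-yl]-5-hydroxy-2-(4-methoxyphenyl)-4H-chromen-4-one F6. Hydrogenolysis of F6 (H2, Pd/C, THF–MeOH) gives the target 18.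

Further compounds
F1 | step 7 | 7-(benzyloxy)-5-hydroxy-6-iodo-2-(4-methoxyphenyl)-4H-chromen-4-one | COc1ccc(cc1)-c1cc(=O)c2c(O)c(I)c(OCc3ccccc3)cc2o1
F2 | step 7 | 1-[6-(benzyloxy)-2-hydroxy-4-(methoxymethoxy)-3-(4,4,5,5-tetramethyl-1,3,2-dioxaborolan-2-yl)phenyl]ethanone | CC(=O)c1c(O)c(B2OC(C)(C)C(C)(C)O2)c(OCOC)cc1OCc1ccccc1
F3 | step 6 | 1-[6-(benzyloxy)-3-bromo-2-[(diisopropylsilyl)oxy]-4-(methoxymethoxy)phenyl]ethanone | CC(=O)c1c(O[SiH](C(C)C)C(C)C)c(Br)c(OCOC)cc1OCc1ccccc1
F4 | step 6 | 1-[6-(benzyloxy)-3-bromo-2-{[bromo(diisopropyl)silyl]oxy}-4-(methoxymethoxy)phenyl]ethanone | CC(=O)c1c(O[Si](Br)(C(C)C)C(C)C)c(Br)c(OCOC)cc1OCc1ccccc1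
F5 | step 8 | 1-[4-(benzyloxy)phenyl]-3-{6-(benzyloxy)-3-[7-(benzyloxy)-5-hydroxy-2-(4-methoxyphenyl)-4-oxo-4H-chromen-6-yl]-2-hydroxy-4-(methoxymethoxy)phenyl}propane-1,3-dione | COc1ccc(cc1)-c1cc(=O)c2c(O)c(-c3c(O)c(C(=O)CC(=O)c4ccc(OCc5ccccc5)cc4)c(OCc4ccccc4)cc3OCOC)c(OCc3ccccc3)cc2o1
F6 | step 8 | 7-(benzyloxy)-6-[5-(benzyloxy)-2-(4-(benzyloxy)phenyl)-7-hydroxy-4-oxo-4H-chromen-8-yl]-5-hydroxy-2-(4-methoxyphenyl)-4H-chromen-4-one | COc1ccc(-c2cc(=O)c3c(O)c(-c4c(O)cc(OCc5ccccc5)c5c(=O)cc(-c6ccc(OCc7ccccc7)cc6)oc45)c(OCc4ccccc4)cc3o2)cc1
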